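## The problem

Lespeflorin A1 (14) is a (2S)-flavanone: a 2,3-dihydro-4H-chromen-4-one whose benzo ring is substituted on five of six carbons (C4a acyl, C6 prenyl, C7 OH, C8 prenyl, C8a O1) and whose only stereocentre, C2, carries a 4-methoxyphenyl group. The contiguous C-prenyl/O/C-prenyl/O array is not found in any cheap arene, and direct electrophilic prenylation of a resorcinol ring gives O- and C-alkylation, at C6 and at C8, in mono and bis form side by side. C2 has no neighbouring stereocentre to control it, so a reagent must set it. It is also fragile: deprotonation at C3 expels O1 (E1cB) to a 2'-hydroxychalcone that recloses without selectivity, so base applied after C2 is set costs enantiopurity. The prenyl groups flank a free phenol and close to chromans under acid, and they exclude hydrogenation and strong oxidants late in the route.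

The feature that the key step uses is the position of the two prenylated carbons relative to both ring oxygens. C8 is ortho to O1 and to O7; C6 is ortho to O7 and para to O1; the only other ortho/para partner of either oxygen, C4a, is blocked by C4. An allyl group started on either oxygen can therefore come to rest only on C6 or C8 by [3,3] shifts, and the shift that empties O1 releases the phenol that closes the O1–C2 bond of the pyranone. A second feature serves the stereocentre: C2 is the β-carbon of the C2=C3–C4=O enone of the corresponding chromone, so the aryl group and the configuration can be introduced together on a flat, achiral ring.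

## Retrosynthesis

**14 from 13.** The last cut is the acetyl C–O bond at O7 of (2S)-7-acetoxyflavanone 13. An acetate is chosen over an ether because it can be put on in the flask of the key step. It also makes O7, which is para to C4a, a weaker donor toward the enone. It leaves by near-neutral acyl transfer, which neither C2 nor the prenyl groups should notice.

**13 from 11 and 12.** The C2–C1' bond is cut, giving 7-acetoxy-6,8-diprenylchromone 11 and 4-methoxyphenylboronic acid 12. The neighbouring cut, O1–C2, leads to a chalcone whose ring closure is reversible, so the bond that defines the stereocentre is also the one that breaks. The C–C bond does not reopen. The precursor 11 is achiral and planar. The forward reaction is a rhodium-catalysed enantioselective 1,4-arylation that must deliver the aryl group to the Re face of C2 and leave the aryl acetate and the two trisubstituted alkenes alone.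

**11 from 9 and 10.** Both Me2C= termini are cut, giving 7-acetoxy-6,8-diallylchromone 9 and 2-methylbut-2-ene 10. A prenyl group cannot be carried through the sigmatropic step: an ortho shift would deliver it as a 1,1-dimethylallyl group and a para shift as a prenyl group, so the two modes would give different products. Allyl is the same after one or two shifts, so the gem-dimethyl termini are added afterwards by a double cross-metathesis. The forward reaction must exchange both terminal alkenes and leave the endocyclic C2=C3 bond alone.

**9 from 5 (key disconnection).** Three bonds are cut at once: C6–allyl, C8–allyl and O1–C2. Each aryl–allyl bond is traced back to an O-allyl ether by a [3,3] shift. O1–C2 is traced back to an enaminone that the freed phenol closes with loss of dimethylamine. The precursor is (2E)-1-[2,4-bis(allyloxy)phenyl]-3-(dimethylamino)prop-2-en-1-one 5, a 1,2,4-trisubstituted benzene. The cascade passes through mono-rearranged phenol 6, diallyl hydroxy-enaminone 7 and 6,8-diallyl-7-hydroxychromone 8 to a pentasubstituted bicycle. The neighbouring option, Claisen chemistry on a preformed 7-hydroxychromone, has only O7 to carry allyl and needs two separate ether/rearrangement rounds. Here O1 carries the second allyl group before it becomes the ring oxygen. The forward reaction asks for both shifts to run to completion, one of them in the para mode, and for ring closure to follow.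

**5 from 3 and 4; 3 from 1 and 2.** The enaminone C2 carbon comes from N,N-dimethylformamide dimethyl acetal 4 by condensation with the methyl ketone 2,4-bis(allyloxy)acetophenone 3. Compound 3 comes from 2,4-dihydroxyacetophenone 1 and allyl bromide 2 by double O-alkylation. Both reactions are routine, and the absence of a free OH in 3 keeps the acetal from acting as a methylating agent.

## Roads not taken

**Alternative 1:** the route most chemists would draw first. The cuts are O1–C2 and the chalcone Cα=Cβ bond. Forward: direct C-prenylation of 1 to the diprenyl ketone A1, Claisen–Schmidt condensation with 4-methoxybenzaldehyde to chalcone A2, then a catalyst-controlled intramolecular oxa-Michael closure.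
- A1 would come from an ambident phenoxide with three nucleophilic sites (O, C3, C5) and no element that enforces the bis-C pattern.
- In A2 the stereo-defining step is the reversible one, so kinetic selectivity is exposed to equilibration under the conditions that create it.
- The reliable enantioselective versions need an extra ester at C3, whose acidic removal is at odds with ortho-prenyl phenols.
- The free 4'-OH of A2 is para to the carbonyl and, once deprotonated, deactivates the enone, so protection steps are added.
- The chosen plan fixes the substitution pattern by ring topology and makes the stereocentre by an irreversible C–C bond formation.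

**Alternative 2:** both aryl–prenyl bonds are cut last, on the preformed flavanone A3. Forward: 6,8-dibromination to A4 and a double Pd-catalysed coupling with a prenyl-metal reagent, or two rounds of reverse-prenyl ether formation and Claisen rearrangement from O7.
- The stereocentre is made early and must then survive basic coupling media or repeated heating with base present, which are the conditions of the E1cB ring opening.
- Prenyl-metal reagents can couple through their α- or γ-carbon, and here they would have to do so cleanly twice at hindered positions.
- With O1 already in the ring, only O7 can carry an allyl unit. The two rounds cannot be merged, and the first goes to C8 by preference, not by necessity.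
- The chosen plan does all arene substitution on achiral material and sets C2 after the prenyl groups are in place.

**Alternative 3:** O1–C2 is cut as an SN2 bond. Forward: Mitsunobu closure of the (R)-carbinol A5 with inversion, the carbinol coming from an asymmetric aldol reaction or ketone reduction.
- A 4-methoxybenzylic carbinol ionises easily, so an SN1 component with loss of configuration is expected.
- The β-hydroxy ketone can also eliminate to the chalcone.
- The phenol at C4 must be masked and unmasked, and the stereocentre and the ring are made in separate steps.
- The chosen plan needs one protecting group and forms the C2 stereocentre and the C2–aryl bond in a single step.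

Key step: step 3

Remarks and assumptions:
- The descriptor [C@@H] at C2 of the target SMILES corresponds to 2S (priorities O1 > C1' > C3 > H).
- The sense of induction in step 5 is assumed from the (S)-BINAP/cyclohexenone case of the same reaction class. The spatially corresponding face is the Re face of C2 of 11 and leads to 2S. If the chromone binds the other way round, the (R)-ligand is used and nothing else changes.
- Compounds whose carbon atoms end up in the target are numbered as reactants; other reagents stand on the reagent line.

## Steps

Step 1
Reactants: 1 2,4-dihydroxyacetophenone; 2 allyl bromide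
Product: 3 1-[2,4-bis(prop-2-en-1-yloxy)phenyl]ethan-1-one
Conditions: 2 (2.6 equiv), K2CO3 (3 equiv), DMF, 60 °C
Reagents that add atoms: none
Why: Williamson ether synthesis; with excess base in DMF the hydrogen-bonded 2-OH is alkylated as well as the 4-OH, and O-alkylation by a primary allylic bromide in a dipolar aprotic solvent should outrun C-alkylation.

Step 2
Reactants: 3 1-[2,4-bis(prop-2-en-1-yloxy)phenyl]ethan-1-one; 4 N,N-dimethylformamide dimethyl acetal
Product: 5 (2E)-1-[2,4-bis(prop-2-en-1-yloxy)phenyl]-3-(dimethylamino)prop-2-en-1-one
Conditions: 4 (3 equiv), toluene, 110 °C, MeOH distilled off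
Reagents that add atoms: none
Why: Enaminone condensation of an aryl methyl ketone with an amide acetal; there is no free OH for the acetal to methylate, and the push–pull alkene should settle as the E isomer.

Step 3
Reactants: 5 (2E)-1-[2,4-bis(prop-2-en-1-yloxy)phenyl]-3-(dimethylamino)prop-2-en-1-one
Product: 9 4-oxo-6,8-di(prop-2-en-1-yl)-4H-chromen-7-yl acetate, via mono-rearranged phenol 6 (not isolated), via diallyl hydroxy-enaminone 7 (not isolated), via 6,8-diallyl-7-hydroxychromone 8 (not isolated)
Conditions: PhNEt2, 205–215 °C, N2 sweep; then 25 °C, Ac2O, DMAP (cat.)
Reagents that add atoms: acetic anhydride, CC(=O)OC(C)=O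
Why: Mechanism: the 4-O-allyl group of 5 moves by an aromatic Claisen ([3,3]) shift to an ortho carbon (C3 in 6); the 2-O-allyl group then finds both of its ortho carbons substituted, so its [3,3] shift is followed by a Cope shift to the para carbon C5 and enolisation (para-Claisen rearrangement), which gives 7 and frees the 2-OH. That phenol adds to the β-carbon of the enaminone and dimethylamine is expelled, closing the pyranone of 8 by 6-endo-trig addition–elimination; the amine is swept out with nitrogen so that it cannot reopen the ring. The closest known reactions are the ortho- and para-Claisen rearrangements of resacetophenone allyl ethers and the cyclisation of o-hydroxyaryl enaminones to chromones, joined here in one heating period. The selectivity needed is positional and the substrate secures it by convergence: either oxygen can deliver allyl only to C3 or C5 because C1, the one other ortho/para carbon, carries the acyl group and cannot rearomatise, so whichever ether moves first and wherever it lands, the 3,5-diallyl pattern is the only resting point. If the 2-O-allyl group moves first and the ring closes early, the remaining 7-O-allyl group has only C6 open and ends in the same 8. Allyl is used because it is unchanged by the allylic transposition of each shift, so one shift and two shifts give the same substituent; no stereocentre is formed. Acetylation in the cooled amine solution caps the acidic 7-OH as 9 before it can add to a neighbouring allyl group on work-up.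

Step 4
Reactants: 9 4-oxo-6,8-di(prop-2-en-1-yl)-4H-chromen-7-yl acetate; 10 2-methylbut-2-ene
Product: 11 6,8-bis(3-methylbut-2-en-1-yl)-4-oxo-4H-chromen-7-yl acetate
Conditions: Grubbs II (5 mol %), 10/CH2Cl2 (1:1), 40 °C, sealed tube
Reagents that add atoms: none
Why: Olefin cross-metathesis of terminal allylarenes with 2-methylbut-2-ene, the standard allyl-to-prenyl exchange; the large excess of the trisubstituted olefin should drive both termini to Me2C=, the meta-related allyl groups cannot ring-close, and the electron-poor endocyclic C2=C3 bond is not a metathesis partner.

Step 5
Reactants: 11 6,8-bis(3-methylbut-2-en-1-yl)-4-oxo-4H-chromen-7-yl acetate; 12 4-methoxyphenylboronic acid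
Product: 13 (2S)-2-(4-methoxyphenyl)-6,8-bis(3-methylbut-2-en-1-yl)-4-oxo-3,4-dihydro-2H-chromen-7-yl acetate
Conditions: [Rh(OH){(S)-MeO-F12-BIPHEP}]2 (3 mol % Rh), 12 (2.5 equiv), toluene/H2O (10:1), 30 °C
Reagents that add atoms: none
Why: Rhodium-catalysed asymmetric 1,4-addition of an arylboronic acid to a chromone (Hayashi–Miyaura type): transmetallation, insertion of C2=C3 into the Rh–aryl bond and hydrolysis of the rhodium enolate by water. C2 is set by the chiral bisphosphine, which should expose the Re face of C2 and give 2S; the electron-poor ligand is chosen because it allows this sluggish acceptor class to react near room temperature without added base, so the acetate stays on and the product does not ring-open. Isolated trisubstituted alkenes do not insert into Rh–aryl bonds under these conditions.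

Step 6
Reactants: 13 (2S)-2-(4-methoxyphenyl)-6,8-bis(3-methylbut-2-en-1-yl)-4-oxo-3,4-dihydro-2H-chromen-7-yl acetate
Product: 14 Lespeflorin A1, (2S)-7-hydroxy-2-(4-methoxyphenyl)-6,8-bis(3-methylbut-2-en-1-yl)-2,3-dihydro-4H-chromen-4-one
Conditions: NH4OAc (8 equiv), MeOH/H2O (4:1), 25 °C
Reagents that add atoms: none
Why: Near-neutral methanolysis of an activated aryl acetate, whose phenol is para to the ketone and a good leaving group; the acetyl group leaves as methyl acetate. No base strong enough to deprotonate C3 is present, so ring opening to the chalcone and loss of configuration at C2 are not expected, and without acid the prenyl groups should not cyclise.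

## Compound list

1 | 2,4-dihydroxyacetophenone | CC(=O)c1ccc(O)cc1O | starting material
2 | allyl bromide (3-bromoprop-1-ene) | C=CCBr | starting material
3 | 1-[2,4-bis(prop-2-en-1-yloxy)phenyl]ethan-1-one | CC(=O)c1ccc(OCC=C)cc1OCC=C | intermediate
4 | N,N-dimethylformamide dimethyl acetal | COC(OC)N(C)C | starting material
5 | (2E)-1-[2,4-bis(prop-2-en-1-yloxy)phenyl]-3-(dimethylamino)prop-2-en-1-one | CN(C)/C=C/C(=O)c1ccc(OCC=C)cc1OCC=C | intermediate
6 | (2E)-3-(dimethylamino)-1-[4-hydroxy-3-(prop-2-en-1-yl)-2-(prop-2-en-1-yloxy)phenyl]prop-2-en-1-one | CN(C)/C=C/C(=O)c1ccc(O)c(CC=C)c1OCC=C | intermediate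
7 | (2E)-1-[2,4-dihydroxy-3,5-di(prop-2-en-1-yl)phenyl]-3-(dimethylamino)prop-2-en-1-one | CN(C)/C=C/C(=O)c1cc(CC=C)c(O)c(CC=C)c1O | intermediate
8 | 7-hydroxy-6,8-di(prop-2-en-1-yl)-4H-chromen-4-one | O=c1ccoc2c(CC=C)c(O)c(CC=C)cc12 | intermediate
9 | 4-oxo-6,8-di(prop-2-en-1-yl)-4H-chromen-7-yl acetate | CC(=O)Oc1c(CC=C)cc2c(=O)ccoc2c1CC=C | intermediate
10 | 2-methylbut-2-ene | CC=C(C)C | starting material
11 | 6,8-bis(3-methylbut-2-en-1-yl)-4-oxo-4H-chromen-7-yl acetate | CC(=O)Oc1c(CC=C(C)C)cc2c(=O)ccoc2c1CC=C(C)C | intermediate
12 | 4-methoxyphenylboronic acid | COc1ccc(B(O)O)cc1 | starting material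
13 | (2S)-2-(4-methoxyphenyl)-6,8-bis(3-methylbut-2-en-1-yl)-4-oxo-3,4-dihydro-2H-chromen-7-yl acetate | COc1ccc([C@@H]2CC(=O)c3cc(CC=C(C)C)c(OC(C)=O)c(CC=C(C)C)c3O2)cc1 | intermediate
14 | Lespeflorin A1, (2S)-7-hydroxy-2-(4-methoxyphenyl)-6,8-bis(3-methylbut-2-en-1-yl)-2,3-dihydro-4H-chromen-4-one | COc1ccc([C@@H]2CC(=O)c3cc(CC=C(C)C)c(O)c(CC=C(C)C)c3O2)cc1 | target

## Step count and risk

Total step count: 6. Longest linear sequence: 6 steps (1 to 14).

**Step 3 (key step).** The cascade may stall after the first shift, or the enaminone may be consumed thermally before O1 is set free. On prolonged heating the acidic 7-OH may also add across a neighbouring allyl group and close a dihydrofuran ring. The fallback separates rearrangement from ring construction. It sets out from 3, which is heated in PhNEt2 without an enaminone present; the same convergent double Claisen rearrangement should give 1-[2,4-dihydroxy-3,5-di(prop-2-en-1-yl)phenyl]ethan-1-one F1. Formylation of the methyl ketone (HCO2Et, NaH, THF) should give the β-keto aldehyde as its cyclic hemiacetal, 2,7-dihydroxy-6,8-di(prop-2-en-1-yl)-2,3-dihydro-4H-chromen-4-one F2. Cyclodehydration (AcOH, cat. HCl; allyl groups tolerate this where prenyl groups would not) gives 8 as an isolated compound. Acetylation (Ac2O, pyridine) then rejoins the route at 9.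

**Step 5.** Enantioface discrimination on this substrate may be insufficient. The insertion may also be slow, so that protodeboronation of the electron-rich boronic acid takes over. Partial loss of the acetyl group would give a phenoxide that deactivates the enone. The fallback gives up catalyst control in favour of resolution with recycling. It sets out from 11, which is arylated with 12 under the more active achiral diene catalyst [Rh(OH)(cod)]2 (dioxane/H2O) to give racemic 2-(4-methoxyphenyl)-6,8-bis(3-methylbut-2-en-1-yl)-4-oxo-3,4-dihydro-2H-chromen-7-yl acetate F3. Preparative chromatography on a polysaccharide chiral stationary phase separates 13, where the route is rejoined, from the (2R)-acetate F4. F4 is returned to F3 by reversible ring opening and reclosure under catalytic base and resolved again.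

**Step 6.** Acyl transfer at the doubly ortho-substituted ester may be slow. Forcing it with stronger base would start the C3-deprotonation/ring-opening/reclosure sequence and erode the configuration at C2. The fallback removes base from the end of the route by carrying the phenol as a silyl ether. It sets out from 8, isolated by leaving out the anhydride quench of step 3. Silylation (TBSCl, imidazole, DMF) gives 7-[(tert-butyldimethylsilyl)oxy]-6,8-di(prop-2-en-1-yl)-4H-chromen-4-one F5. Cross-metathesis as in step 4 gives 7-[(tert-butyldimethylsilyl)oxy]-6,8-bis(3-methylbut-2-en-1-yl)-4H-chromen-4-one F6. Arylation as in step 5 gives (2S)-7-[(tert-butyldimethylsilyl)oxy]-2-(4-methoxyphenyl)-6,8-bis(3-methylbut-2-en-1-yl)-2,3-dihydro-4H-chromen-4-one F7. Buffered fluoride (HF·pyridine, THF, 0 °C) cleaves the Si–O bond without base and rejoins the route at 14.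

## Further compounds

F1 | step 3 | 1-[2,4-dihydroxy-3,5-di(prop-2-en-1-yl)phenyl]ethan-1-one | CC(=O)c1cc(CC=C)c(O)c(CC=C)c1O
F2 | step 3 | 2,7-dihydroxy-6,8-di(prop-2-en-1-yl)-2,3-dihydro-4H-chromen-4-one (racemic hemiacetal) | O=C1CC(O)Oc2c(CC=C)c(O)c(CC=C)cc12
F3 | step 5 | racemic 2-(4-methoxyphenyl)-6,8-bis(3-methylbut-2-en-1-yl)-4-oxo-3,4-dihydro-2H-chromen-7-yl acetate | COc1ccc(C2CC(=O)c3cc(CC=C(C)C)c(OC(C)=O)c(CC=C(C)C)c3O2)cc1
F4 | step 5 | (2R)-2-(4-methoxyphenyl)-6,8-bis(3-methylbut-2-en-1-yl)-4-oxo-3,4-dihydro-2H-chromen-7-yl acetate | COc1ccc([C@H]2CC(=O)c3cc(CC=C(C)C)c(OC(C)=O)c(CC=C(C)C)c3O2)cc1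
F5 | step 6 | 7-[(tert-butyldimethylsilyl)oxy]-6,8-di(prop-2-en-1-yl)-4H-chromen-4-one | CC(C)(C)[Si](C)(C)Oc1c(CC=C)cc2c(=O)ccoc2c1CC=C
F6 | step 6 | 7-[(tert-butyldimethylsilyl)oxy]-6,8-bis(3-methylbut-2-en-1-yl)-4H-chromen-4-one | CC(C)(C)[Si](C)(C)Oc1c(CC=C(C)C)cc2c(=O)ccoc2c1CC=C(C)C
F7 | step 6 | (2S)-7-[(tert-butyldimethylsilyl)oxy]-2-(4-methoxyphenyl)-6,8-bis(3-methylbut-2-en-1-yl)-2,3-dihydro-4H-chromen-4-one | COc1ccc([C@@H]2CC(=O)c3cc(CC=C(C)C)c(O[Si](C)(C)C(C)(C)C)c(CC=C(C)C)c3O2)cc1
A1 | alternative 1 | 1-[2,4-dihydroxy-3,5-bis(3-methylbut-2-en-1-yl)phenyl]ethan-1-one | CC(=O)c1cc(CC=C(C)C)c(O)c(CC=C(C)C)c1O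
A2 | alternative 1 | (2E)-1-[2,4-dihydroxy-3,5-bis(3-methylbut-2-en-1-yl)phenyl]-3-(4-methoxyphenyl)prop-2-en-1-one | COc1ccc(/C=C/C(=O)c2cc(CC=C(C)C)c(O)c(CC=C(C)C)c2O)cc1
A3 | alternative 2 | (2S)-7-hydroxy-2-(4-methoxyphenyl)-2,3-dihydro-4H-chromen-4-one | COc1ccc([C@@H]2CC(=O)c3ccc(O)cc3O2)cc1
A4 | alternative 2 | (2S)-6,8-dibromo-7-hydroxy-2-(4-methoxyphenyl)-2,3-dihydro-4H-chromen-4-one | COc1ccc([C@@H]2CC(=O)c3cc(Br)c(O)c(Br)c3O2)cc1
A5 | alternative 3 | (3R)-3-hydroxy-1-[2-hydroxy-4-(methoxymethoxy)-3,5-bis(3-methylbut-2-en-1-yl)phenyl]-3-(4-methoxyphenyl)propan-1-one | COCOc1c(CC=C(C)C)cc(C(=O)C[C@@H](O)c2ccc(OC)cc2)c(O)c1CC=C(C)C
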